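Which flask, cedar or larch, ends with the higher share of target in all that became target or side product?

| flask | starting material | partner | free catalyst | temperature | remark | time |
|---|---|---|---|---|---|---|
| Tuesday's | 0.020 M | 0.0035 M | 100 µM | 50 °C | run made earlier |  |
| Saturday's | 0.020 M | 0.013 M | 100 µM | 83 °C | run made earlier |  |
| cedar | 0.020 M | 0.0190 M | 100 µM |  | at 35 °C until 15 min, from then on at 95 °C | 30 min |
| larch | 0.020 M | 0.00600 M | 100 µM |  | at 35 °C throughout | 30 min |

* which of the two ends with the higher share of target in all that became target or side product ("neither" if they lie within 2 percentage points) (cedar / larch / neither)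
* share of target in all that became target or side product, cedar
* share of target in all that became target or side product, larch

- percent here means starting material units held: one side product counts as two
- the share counts what is present at the end, not what went on to other products

| run | time / min | target / % | side product / % |
|---|---|---|---|
| Tuesday's | 3.00 | 1.3 | 15.7 |
| Tuesday's | 6.00 | 2.9 | 25.6 |
| Tuesday's | 10.0 | 2.3 | 32.7 |
| Tuesday's | 12.0 | 1.2 | 34.1 |
| Tuesday's | 15.0 | 0 | 34.2 |
| Saturday's | 0.250 | 11.4 | 27.5 |
| Saturday's | 0.500 | 12.2 | 53.4 |
| Saturday's | 0.667 | 12.5 | 64.4 |
| Saturday's | 1.33 | 19.5 | 81.5 |
| Saturday's | 3.00 | 17.7 | 80.9 |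

(readings scatter by 1 percentage point)

I read the table row against row. Tuesday's side product stopped at 34.2%, about twice the partner charge of 17.5%, so I took each partner to make one target and each target to carry a second starting material into side product. Target is then the small correction, and partner left is the charge less target less side product divided by 2.

On that count Tuesday's row at 3.00 min leaves 8.35% partner, and the row at 6.00 min leaves 1.80%. Between those two Tuesday rows, as read, 4.95% of target burnt while 6.55% of partner turned over. The constant of that burning, over the pseudo-first-order constant of partner, is my selectivity factor, 118 /M. Multiplied by a concentration of starting material, it gives the burn ratio: how many times faster target goes than partner.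

The first rows give partner constants of 0.247 /min on Tuesday and 1.96 /min on Saturday. A straight line in their logarithm against temperature gives 0.0962 /min at 35 °C. So larch should keep 5.58% of its partner. Its mean starting material of 0.0140 M gives a burn ratio of 1.65. The consecutive-reaction formula, target over partner charge equal to (x − x^a)/(a − 1), then gives 2.17% target and a share of 3.98%.

In cedar, 2 units per partner exceed the charge, so starting material is the limiting reagent. I chose cedar but gave no number, its 95 °C lying above both runs.

The forecast said cedar, with 27% for cedar and 5% for larch, and held that “Target selectivity rises with temperature.”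

The flasks gave cedar: 17.4% in cedar and 2.99% in larch. Cedar held 41.7% target at 15.0 min and 12.3% at 30.0 min, with 29.5% over-reaction product, while side product stayed at 58.3%.

    partner + free catalyst ⇌ catalyst intermediate A (K = 64.0 /M, k = 1800 /M/min, Ea = 47.0 kJ/mol, ΔH = 16.0 kJ/mol)
    catalyst intermediate A → catalyst intermediate B (k = 76.0 /min, Ea = 65.0 kJ/mol)
    starting material + catalyst intermediate B ⇌ catalyst intermediate C (K = 1000 /M, k = 69000 /M/min, Ea = 43.0 kJ/mol, ΔH = −13.0 kJ/mol)
    catalyst intermediate C → free catalyst + target (k = 260 /min, Ea = 73.0 kJ/mol)
    target → over-reaction product (k = 1.60 × 10⁻⁴ /min, Ea = 98.0 kJ/mol)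
    starting material + target → side product (k = 16.0 /M/min, Ea = 66.0 kJ/mol)
    (constants at 35 °C)

In larch, the factor with the mean of the charge and the 43.1% starting material left gives a burn ratio of 1.69. With 2.24% of partner left, that makes 0.901% target against 1.70% found. A neighbouring flask, larch kept at 20 °C, held 67.3% starting material and 32.9% of its partner. The same factor, carried unchanged, gives a burn ratio of 1.98, 6.69% target against 7.52% found, and a share of 20.0% against 23.0%.

The numbers in the tables stem from a simulated flask for substances that don't exist; scatter was added.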